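**Retrosynthetic overview**

1. The C50 diol comes from iBu2AlH reduction of the C50 bis(ethyl ester), which comes from a double Wittig reaction of two C15 phosphonium salts with the C10 trienedial (forms C11=C12 and C11'=C12').
2. The C15 salt comes from acid ionisation/dehydration of a dienediol, made by semi-hydrogenation of the adduct of a C6 enynol acetylide with a 3-substituted 2,2,6-trimethylcyclohexanone.
3. Key disconnection: C1–C6 of that cyclohexanone, made by intramolecular addition of an acyl anion equivalent (carbene-bound Breslow intermediate of an α-methyl aldehyde) to the internal carbon of an isopropenyl group. This closes the ring and creates the gem-dimethyl carbon in one event.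
4. The acyclic aldehyde comes from one-carbon homologation of the methyl ketone and Wittig extension of the aldehyde arm of (3R)-6-oxo-3-(prop-1-en-2-yl)heptanal, obtained by periodate cleavage of (R)-limonene oxide, which supplies the C2 stereocentre.
5. Ring order: each of the two identical six-membered end rings is closed once, at the C16 stage, before chain extension; the two halves are joined last.

Assumption: the target is the all-E (2R,2'R) isomer drawn (C.p. 450); commercial (+)-limonene 1,2-oxide is used as its cis/trans mixture, and epimers at carbons that later become sp2 are carried on unseparated.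

**Route**

Step 1
Reactants: 1 (4R)-limonene 1,2-oxide
Product: 3 (3R)-6-oxo-3-(prop-1-en-2-yl)heptanal, via menthene diol 2 (not isolated)
Conditions: H5IO6 (1.1 equiv), THF/H2O, 0 °C to rt
Reagents that add atoms: water, O
Why: Acid opens the epoxide to the 1,2-diol and periodate cleaves the glycol (Malaprade cleavage) while the isopropenyl group and the remote stereocentre are untouched, so the (R) centre that becomes C2 of the target is taken directly from the chiral pool.

Step 2
Reactants: 3 (3R)-6-oxo-3-(prop-1-en-2-yl)heptanal; 4 ethyl 2-(triphenylphosphoranylidene)propanoate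
Product: 5 ethyl (2E,5R)-2-methyl-8-oxo-5-(prop-1-en-2-yl)non-2-enoate
Conditions: CH2Cl2, rt
Reagents that add atoms: none
Why: The stabilised ylide reacts only with the aldehyde and not with the methyl ketone (Wittig olefination) and gives the (E)-2-methyl enoate with high selectivity, which fixes the side-chain alkene geometry of the target.

Step 3
Reactants: 5 ethyl (2E,5R)-2-methyl-8-oxo-5-(prop-1-en-2-yl)non-2-enoate; 6 (methoxymethyl)triphenylphosphonium chloride
Product: 9 ethyl (2E,5R)-2,8-dimethyl-9-oxo-5-(prop-1-en-2-yl)non-2-enoate, via methoxymethylidene ylide 7 (not isolated), via enol ether 8 (not isolated)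
Conditions: KOtBu, THF, 0 °C to rt; then 2 M HCl, THF, rt
Reagents that add atoms: water, O
Why: Wittig methoxymethylenation of the ketone followed by mild acid hydrolysis of the enol ether is the standard one-carbon homologation to an α-methyl aldehyde; the new α-centre is an epimer mixture, which does not matter because this carbon becomes sp2 (C5) in step 7.

Step 4
Reactants: 9 ethyl (2E,5R)-2,8-dimethyl-9-oxo-5-(prop-1-en-2-yl)non-2-enoate
Product: 10 ethyl (2E)-2-methyl-4-[(1R)-2,2,4-trimethyl-3-oxocyclohexyl]but-2-enoate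
Conditions: 3-(2,4,6-trimethylphenyl)-4,5,6,7-tetrahydro-1,3-benzothiazol-3-ium perchlorate (20 mol %), 1,8-diazabicyclo[5.4.0]undec-7-ene (40 mol %), 1,4-dioxane (0.05 M), 120 °C, sealed tube, argon
Reagents that add atoms: none
Why: Proposed new method: the thiazolylidene turns the aldehyde into its Breslow intermediate, an acyl anion equivalent, whose carbon adds to the internal carbon of the tethered isopropenyl group while the enol O–H proton passes to the terminal CH2 in a six-membered Conia-ene-like transition state, so the carbonyl carbon and the Markovnikov alkene carbon (both electrophilic sites in ordinary polar chemistry) are joined, closing the ring and creating the gem-dimethyl carbon with no cation next to the stereocentre; the closest known reaction is the carbene-catalysed intramolecular hydroacylation of unactivated 1,1-disubstituted alkenes in 2-(methallyloxy)benzaldehydes, which has the same four-atom tether, and the α-branched aldehyde disfavours acyloin dimerisation (the ring carbon α to the ketone is an irrelevant epimer mixture).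

Step 5
Reactants: 10 ethyl (2E)-2-methyl-4-[(1R)-2,2,4-trimethyl-3-oxocyclohexyl]but-2-enoate; 11 (2E)-3-methylpent-2-en-4-yn-1-ol (2.5 equiv)
Product: 13 ethyl (2E)-4-[(1R)-3-hydroxy-3-[(3E)-5-hydroxy-3-methylpent-3-en-1-yn-1-yl]-2,2,4-trimethylcyclohexyl]-2-methylbut-2-enoate, via dilithio enynol 12 (not isolated)
Conditions: nBuLi (2 equiv per 11), THF, −78 to −20 °C; then 10, −78 to 0 °C; aq. NH4Cl
Reagents that add atoms: none
Why: 1,2-Addition of a lithium acetylide to the ketone is the classical way to attach the C6 unit to trimethylcyclohexanones; at low temperature the acetylide adds to the ketone much faster than to the hindered conjugated ester, and the new carbinol centre is destroyed again in step 7.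

Step 6
Reactants: 13 ethyl (2E)-4-[(1R)-3-hydroxy-3-[(3E)-5-hydroxy-3-methylpent-3-en-1-yn-1-yl]-2,2,4-trimethylcyclohexyl]-2-methylbut-2-enoate
Product: 14 ethyl (2E)-4-[(1R)-3-hydroxy-3-[(1Z,3E)-5-hydroxy-3-methylpenta-1,3-dien-1-yl]-2,2,4-trimethylcyclohexyl]-2-methylbut-2-enoate
Conditions: H2 (1 atm, 1 equiv uptake), Pd/CaCO3 poisoned with Pb(OAc)2, quinoline, EtOAc, rt
Reagents that add atoms: none
Why: Lindlar-type semi-hydrogenation stops at the (Z)-alkene and leaves the trisubstituted alkenes and the ester untouched.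

Step 7
Reactants: 14 ethyl (2E)-4-[(1R)-3-hydroxy-3-[(1Z,3E)-5-hydroxy-3-methylpenta-1,3-dien-1-yl]-2,2,4-trimethylcyclohexyl]-2-methylbut-2-enoate
Product: 15 [(2E,4E)-5-[(5R)-5-[(2E)-4-ethoxy-3-methyl-4-oxobut-2-en-1-yl]-2,6,6-trimethylcyclohex-1-en-1-yl]-3-methylpenta-2,4-dien-1-yl]triphenylphosphonium bromide
Conditions: PPh3·HBr (1.05 equiv), MeOH/CH2Cl2, 0 °C to rt; crystallise
Reagents that add atoms: triphenylphosphine hydrobromide, Br.c1ccc(cc1)P(c1ccccc1)c1ccccc1
Why: Acid ionises the tertiary bis-allylic alcohol, loss of the ring proton gives the tetrasubstituted C5=C6 alkene, and ionisation of the primary allylic alcohol gives a fully conjugated cation that PPh3 captures at its primary terminus (SN1-type allylic substitution with dehydration, as in the vinyl-ionol route to C15 Wittig salts), the delocalised cation also turning the 7Z alkene into 7E.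

Step 8
Reactants: 15 the C15 phosphonium bromide (2.2 equiv); 16 (2E,4E,6E)-2,7-dimethylocta-2,4,6-trienedial
Product: 19 (2R,2'R)-2,2'-bis[(2E)-3-(ethoxycarbonyl)but-2-en-1-yl]-β,β-carotene, via phosphorus ylide 17 (not isolated), via apo-aldehyde 18 (not isolated)
Conditions: NaOEt, EtOH/CH2Cl2, −10 °C to rt; then heptane, reflux, dark, argon
Reagents that add atoms: none
Why: Double Wittig olefination of the C10 dialdehyde with the semi-stabilised C15 ylide builds C11=C12 and C11'=C12', and the Z isomers formed are converted into the all-E polyene by thermal isomerisation; the isolated esters do not react with the ylide.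

Step 9
Reactants: 19 (2R,2'R)-2,2'-bis[(2E)-3-(ethoxycarbonyl)but-2-en-1-yl]-β,β-carotene
Product: 20 (2R,2'R)-2,2'-bis[(2E)-4-hydroxy-3-methylbut-2-en-1-yl]-β,β-carotene (C.p. 450)
Conditions: iBu2AlH (5 equiv), CH2Cl2, −78 to −40 °C; aq. KNaC4H4O6
Reagents that add atoms: none
Why: iBu2AlH reduces both conjugated esters by 1,2-addition to the (E)-allylic alcohols without touching the polyene or the two stereocentres.

**Compound list**

1 | (4R)-limonene 1,2-oxide, cis/trans mixture | CC12CC[C@@H](C(C)=C)CC1O2 | starting material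
2 | (4R)-1-methyl-4-(prop-1-en-2-yl)cyclohexane-1,2-diol | CC1(O)CC[C@@H](C(C)=C)CC1O | intermediate
3 | (3R)-6-oxo-3-(prop-1-en-2-yl)heptanal | CC(=O)CC[C@H](CC=O)C(C)=C | intermediate
4 | ethyl 2-(triphenylphosphoranylidene)propanoate | CCOC(=O)C(C)=P(c1ccccc1)(c1ccccc1)c1ccccc1 | starting material
5 | ethyl (2E,5R)-2-methyl-8-oxo-5-(prop-1-en-2-yl)non-2-enoate | CC(=O)CC[C@H](C/C=C(\C)C(=O)OCC)C(C)=C | intermediate
6 | (methoxymethyl)triphenylphosphonium chloride | COC[P+](c1ccccc1)(c1ccccc1)c1ccccc1.[Cl-] | starting material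
7 | (methoxymethylidene)triphenylphosphorane | COC=P(c1ccccc1)(c1ccccc1)c1ccccc1 | intermediate
8 | ethyl (2E,5R)-9-methoxy-2,8-dimethyl-5-(prop-1-en-2-yl)nona-2,8-dienoate (enol ether E/Z mixture) | COC=C(C)CC[C@H](C/C=C(\C)C(=O)OCC)C(C)=C | intermediate
9 | ethyl (2E,5R)-2,8-dimethyl-9-oxo-5-(prop-1-en-2-yl)non-2-enoate (C8 epimers) | O=CC(C)CC[C@H](C/C=C(\C)C(=O)OCC)C(C)=C | intermediate
10 | ethyl (2E)-2-methyl-4-[(1R)-2,2,4-trimethyl-3-oxocyclohexyl]but-2-enoate (ring C4 epimers) | CC1CC[C@H](C/C=C(\C)C(=O)OCC)C(C)(C)C1=O | intermediate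
11 | (2E)-3-methylpent-2-en-4-yn-1-ol | C#C/C(C)=C/CO | starting material
12 | dilithium salt of (2E)-3-methylpent-2-en-4-yn-1-ol | [Li+].[Li+].[C-]#C/C(C)=C/C[O-] | intermediate
13 | ethyl (2E)-4-[(1R)-3-hydroxy-3-[(3E)-5-hydroxy-3-methylpent-3-en-1-yn-1-yl]-2,2,4-trimethylcyclohexyl]-2-methylbut-2-enoate | CC1CC[C@H](C/C=C(\C)C(=O)OCC)C(C)(C)C1(O)C#C/C(C)=C/CO | intermediate
14 | ethyl (2E)-4-[(1R)-3-hydroxy-3-[(1Z,3E)-5-hydroxy-3-methylpenta-1,3-dien-1-yl]-2,2,4-trimethylcyclohexyl]-2-methylbut-2-enoate | CC1CC[C@H](C/C=C(\C)C(=O)OCC)C(C)(C)C1(O)/C=C\C(C)=C\CO | intermediate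
15 | [(2E,4E)-5-[(5R)-5-[(2E)-4-ethoxy-3-methyl-4-oxobut-2-en-1-yl]-2,6,6-trimethylcyclohex-1-en-1-yl]-3-methylpenta-2,4-dien-1-yl]triphenylphosphonium bromide | CC1=C(/C=C/C(C)=C/C[P+](c2ccccc2)(c2ccccc2)c2ccccc2)C(C)(C)[C@@H](C/C=C(\C)C(=O)OCC)CC1.[Br-] | intermediate
16 | (2E,4E,6E)-2,7-dimethylocta-2,4,6-trienedial | O=C/C(C)=C/C=C/C=C(C)/C=O | starting material
17 | ylide of 15, ethyl (2E)-2-methyl-4-[(1R)-2,2,4-trimethyl-3-[(1E,3E)-3-methyl-5-(triphenylphosphoranylidene)penta-1,3-dien-1-yl]cyclohex-3-en-1-yl]but-2-enoate | CC1=C(/C=C/C(C)=C/C=P(c2ccccc2)(c2ccccc2)c2ccccc2)C(C)(C)[C@@H](C/C=C(\C)C(=O)OCC)CC1 | intermediate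
18 | ethyl (2E)-2-methyl-4-[(1R)-2,2,4-trimethyl-3-[(1E,3E,5E,7E,9E,11E)-3,7,12-trimethyl-13-oxotrideca-1,3,5,7,9,11-hexaen-1-yl]cyclohex-3-en-1-yl]but-2-enoate (drawn all-E) | CC1=C(/C=C/C(C)=C/C=C/C(C)=C/C=C/C=C(C)/C=O)C(C)(C)[C@@H](C/C=C(\C)C(=O)OCC)CC1 | intermediate
19 | (2R,2'R)-2,2'-bis[(2E)-3-(ethoxycarbonyl)but-2-en-1-yl]-β,β-carotene (all-E) | CC1=C(/C=C/C(C)=C/C=C/C(C)=C/C=C/C=C(C)/C=C/C=C(C)/C=C/C2=C(C)CC[C@H](C/C=C(\C)C(=O)OCC)C2(C)C)C(C)(C)[C@@H](C/C=C(\C)C(=O)OCC)CC1 | intermediate
20 | (2R,2'R)-2,2'-bis[(2E)-4-hydroxy-3-methylbut-2-en-1-yl]-β,β-carotene (C.p. 450, CNP0359519.1) | CC1=C(/C=C/C(C)=C/C=C/C(C)=C/C=C/C=C(C)/C=C/C=C(C)/C=C/C2=C(C)CC[C@H](C/C=C(\C)CO)C2(C)C)C(C)(C)[C@@H](C/C=C(\C)CO)CC1 | target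

**Totals and fallbacks**

Total step count: 9. Longest linear sequence: 9 steps (1 to 20); compounds 4, 6, 11 and 16 are bought.

The three steps most likely to fail are steps 4, 5 and 3.

Step 4 is the largest risk. The carbene hydroacylation has only been shown for aromatic aldehydes with an ortho tether; with 9 the aldehyde may simply be returned or lost to acyloin and aldol products. The fallback sets out from 9 and swaps the acyl anion for a radical ring closure. Fe(acac)3 and PhSiH3 in EtOH/ethylene glycol at 60 °C transfer a hydrogen atom to the CH2 of the isopropenyl group; the tertiary radical adds 6-exo to the aldehyde carbon and the alkoxy radical is reduced, giving ethyl (2E)-4-[(1R)-3-hydroxy-2,2,4-trimethylcyclohexyl]-2-methylbut-2-enoate F1. Oxidation of F1 with Dess–Martin periodinane in CH2Cl2 returns to the route at 10.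

Step 5 may fail because the ketone of 10 is very hindered, so ester attack or enolisation could compete. The fallback sets out from 10 and replaces carbonyl addition by cross-coupling. KN(SiMe3)2 and PhNTf2 in THF at −78 °C give (5R)-5-[(2E)-4-ethoxy-3-methyl-4-oxobut-2-en-1-yl]-2,6,6-trimethylcyclohex-1-en-1-yl trifluoromethanesulfonate F2. Separately, Bu3SnH with PdCl2(PPh3)2 adds to 11 to give (2E,4E)-3-methyl-5-(tributylstannyl)penta-2,4-dien-1-ol F3. Stille coupling of F2 and F3 (Pd2(dba)3, AsPh3, N-methylpyrrolidone, 50 °C) gives ethyl (2E)-4-[(1R)-3-[(1E,3E)-5-hydroxy-3-methylpenta-1,3-dien-1-yl]-2,2,4-trimethylcyclohex-3-en-1-yl]-2-methylbut-2-enoate F4, and PPh3·HBr in MeOH converts F4 into 15, where the route is rejoined (steps 5 to 7 are bypassed).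

Step 3 may fail because the basic ylide can enolise the methyl ketone or deconjugate the enoate, and the hydrolysis must spare the isopropenyl group. The fallback sets out from 5 and uses a sulfur ylide instead. Trimethylsulfonium iodide and KOtBu in DMSO/THF (Corey–Chaykovsky) give ethyl (2E,5R)-2-methyl-7-(2-methyloxiran-2-yl)-5-(prop-1-en-2-yl)hept-2-enoate F5. Catalytic ZnBr2 in CH2Cl2 at 0 °C then induces the Meinwald rearrangement (1,2-hydride shift) of F5 to the aldehyde, returning to the route at 9.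

Further compounds
F1 | step 4 | ethyl (2E)-4-[(1R)-3-hydroxy-2,2,4-trimethylcyclohexyl]-2-methylbut-2-enoate | CC1CC[C@H](C/C=C(\C)C(=O)OCC)C(C)(C)C1O
F2 | step 5 | (5R)-5-[(2E)-4-ethoxy-3-methyl-4-oxobut-2-en-1-yl]-2,6,6-trimethylcyclohex-1-en-1-yl trifluoromethanesulfonate | CC1=C(OS(=O)(=O)C(F)(F)F)C(C)(C)[C@@H](C/C=C(\C)C(=O)OCC)CC1
F3 | step 5 | (2E,4E)-3-methyl-5-(tributylstannyl)penta-2,4-dien-1-ol | CCCC[Sn](CCCC)(CCCC)/C=C/C(C)=C/CO
F4 | step 5 | ethyl (2E)-4-[(1R)-3-[(1E,3E)-5-hydroxy-3-methylpenta-1,3-dien-1-yl]-2,2,4-trimethylcyclohex-3-en-1-yl]-2-methylbut-2-enoate | CC1=C(/C=C/C(C)=C/CO)C(C)(C)[C@@H](C/C=C(\C)C(=O)OCC)CC1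
F5 | step 3 | ethyl (2E,5R)-2-methyl-7-(2-methyloxiran-2-yl)-5-(prop-1-en-2-yl)hept-2-enoate | CC1(CC[C@H](C/C=C(\C)C(=O)OCC)C(C)=C)CO1
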